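The constants used here were drawn at random within sensible limits; the result is computed.

Counted in fractions of the two substrates together, the partner charge is worth at most 55.0% of either product. But the partner also decays by itself, so I ask what share of it the catalyst catches.

left-handed substrate 0.50 M; partner 0.550 M; free catalyst 10 mM; right-handed substrate 0.50 M; time 40 min

    free catalyst + left-handed substrate ⇌ catalyst intermediate A (K1 = 0.68 M⁻¹, k1 = 13 M⁻¹ s⁻¹)
    free catalyst + right-handed substrate ⇌ catalyst intermediate B (K2 = 1.2 M⁻¹, k2 = 260 M⁻¹ s⁻¹)
    partner + catalyst intermediate A → free catalyst + left-handed product (k3 = 1.6 M⁻¹ s⁻¹)
    partner + catalyst intermediate B → free catalyst + right-handed product (k4 = 0.11 M⁻¹ s⁻¹)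
    partner → decomposed reagent (k5 = 0.012 s⁻¹)
    left-handed product ⇌ right-handed product (k6 = 0.015 s⁻¹)
    free catalyst ⇌ dormant form (K7 = 1.5, k7 = 0.029 s⁻¹)

- free catalyst is single-handed; left-handed substrate and right-handed substrate are mirror images of each other, charged as a racemate, each of them at the stated concentration
- the reaction counts as stopped when no species that holds the left-handed substrate and right-handed substrate together changes by six tenths of a point or more over the second half of the time
- run time (flask): 40 min

1. the state of affairs at 40 min: stopped, and by what, or still going (forward and back rates have come level / it is still moving / no working catalyst is left / all of the left-handed substrate has reacted / the partner has run out first)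
2. share of the left-handed substrate and right-handed substrate together used up at 40 min
3. left-handed product at 40 min, in percent of the left-handed substrate and right-handed substrate together charged
4. right-handed substrate at 40 min, in percent of the left-handed substrate and right-handed substrate together charged
5. right-handed product at 40 min, in percent of the left-handed substrate and right-handed substrate together charged

Binding is quick, so I put the catalyst's forms in balance with the substrates at their charge. For each free catalyst there stand 0.340 of intermediate A, 0.60 of intermediate B and 1.5 of dormant form, a total of 3.44. The partner then sees a pseudo-first-order productive rate of 0.00177 s⁻¹, slower than its decay at 0.012 s⁻¹. That alone would send 12.9% of the partner into product.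

The weak link is the dormant form, which is absent at the start. Without it the productive rate is 0.00314 s⁻¹. The excess fades as the dormant form fills. Free catalyst is one part in 1.94 of the catalyst outside the dormant form, so with binding quick this filling relaxes at 0.0343 s⁻¹, a half-life of 0.337 min, shorter than the partner's half-life of 0.839 min, and this adds 2.85%. So the capture share, the fraction of charged partner that ends as product rather than decomposed reagent, is 15.7%.

That gives products of 8.65%. Intermediates A and B hold a further 0.273%, so I commit to a conversion of 8.92%. Of the product made, 10.8% comes from the right-handed substrate, which leaves that substrate at 48.9%. The products interconvert with a half-life of 0.385 min, far shorter than the run, so each stands at 4.33%. The run spans 47.7 partner half-lives, so I expect the partner to end it.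

The forecast says the partner has run out first, with conversion 8.2%, left-handed product 4%, right-handed substrate 48.9% and right-handed product 4%. Its grounds: “The partner decomposes on its own about seven times faster than the catalyst consumes it”. Its conversion lies a little below mine.

The simulation gives the partner has run out first, with conversion 8.14%, left-handed product 3.94%, right-handed substrate 48.9% and right-handed product 3.94%.

The partner is the limiting reagent, with 0% of it left at the end, and its depletion is the main reason conversion stops at 8.14%. In the run without that depletion, conversion reaches 71.6%. The products in this flask amount to 14.3% of the charged partner, against my capture share of 15.7%.

In the neighbour with 2.2 M of partner, the capture share gives products of 34.6%. That flask makes 26.2%, below my figure, and my reckoning held the left-handed substrate at its charge, whereas there it ends at 27.6%.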